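**Plan**
- Retrosynthesis: the C13=C14 enoate goes back to a C13≡C14 alkyne, C18–OAc to an ester and C3=O to an enol-ether oxygen. Ring A is then cut at C5–C10 and C3–C4 (intramolecular Diels–Alder), which opens ring B as well. The acyclic triene is cut at C4=C5, C6–C7, C2=C3, C10–C20 and C1–C2.
- Feature used: ring A holds the contiguous C4 (quaternary), C5 and C10 (quaternary) centres of a cis-fused decalin. Its six atoms split into a C10=C1–C2=C3 diene and a C4=C5 methacrylate-type dienophile, already linked by the C6–C9 chain of ring B.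
- Forward: (R)-limonene is opened to an acyclic unit around C9 whose three arms become the side-chain alkyne, the diene and the dienophile. Rings A and B then arise together in step 17; the side chain, C18 and C3 are finished afterwards.
- Stereochemistry: C9 comes from limonene. The cis fusion (C5, C10) follows from the Z-configured C10=C1 diene bond, C4 from the Z-enoate, and the diene face from 1,3-allylic strain at C9. Both Z-trisubstituted alkenes (C10=C1, C13=C14) come from syn-carbocupration of 2-ynoates.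

Key step: step 17

Remark: C1–C20 follow labdane numbering; "5β-labda" names mean the cis-fused skeleton with 5β-H, 9α-H, 10β-CH3 and C18 on the α face of C4. 4-Methoxybenzyl chloromethyl ether (20) is taken as a purchasable reagent.

**Step 1**
Reactants: 1 (R)-(+)-limonene
Product: 2 (4R)-limonene 1,2-oxide (cis/trans mixture at the epoxide)
Conditions: mCPBA, NaHCO3, CH2Cl2, 0 °C
Reagents that add atoms: mCPBA (3-chloroperoxybenzoic acid), OOC(=O)c1cccc(Cl)c1
Why: Prilezhaev epoxidation should be faster at the trisubstituted ring alkene than at the isopropenyl group, and the epoxide configuration is irrelevant because both carbons become carbonyl groups in step 2.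

**Step 2**
Reactants: 2 (4R)-limonene 1,2-oxide
Product: 4 (3R)-6-oxo-3-(prop-1-en-2-yl)heptanal, via limonene-1,2-diol 3 (not isolated)
Conditions: H5IO6, THF/H2O, 0 °C to rt
Reagents that add atoms: water, O
Why: Periodic acid should open the epoxide to the diol and cleave it in the same pot (Malaprade glycol cleavage), leaving the isopropenyl group and the stereocentre (future C9) untouched.

**Step 3**
Reactants: 4 (3R)-6-oxo-3-(prop-1-en-2-yl)heptanal
Product: 5 (5R)-7,7-dimethoxy-5-(prop-1-en-2-yl)heptan-2-one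
Conditions: HC(OMe)3, CeCl3·7H2O (cat.), MeOH, rt
Reagents that add atoms: trimethyl orthoformate, COC(OC)OC
Why: Cerium-catalysed acetalisation with an orthoformate is selective for aldehydes over ketones, so the aldehyde is masked before the enolate chemistry of step 4.

**Step 4**
Reactants: 5 (5R)-7,7-dimethoxy-5-(prop-1-en-2-yl)heptan-2-one
Product: 8 [(5R)-7,7-dimethoxy-5-(prop-1-en-2-yl)hept-1-yn-1-yl]trimethylsilane, via enol phosphate 6 (not isolated), via lithium acetylide 7 (not isolated)
Conditions: LiN(iPr)2, THF, −78 °C; ClP(O)(OEt)2; LiN(iPr)2 (2.3 equiv), −78 °C to rt; Me3SiCl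
Reagents that add atoms: chlorotrimethylsilane, C[Si](C)(C)Cl
Why: Kinetic enolisation at the methyl group, O-phosphorylation and elimination with excess amide base (methyl ketone to alkyne via the enol phosphate) should give the acetylide, which is C-silylated so that the future C13≡C14 alkyne stays inert until step 19.

**Step 5**
Reactants: 8 [(5R)-7,7-dimethoxy-5-(prop-1-en-2-yl)hept-1-yn-1-yl]trimethylsilane
Product: 9 (3R)-3-(prop-1-en-2-yl)-7-(trimethylsilyl)hept-6-ynal
Conditions: PPTS (cat.), acetone/H2O, 50 °C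
Reagents that add atoms: water, O
Why: Mild acid-catalysed acetal hydrolysis frees the aldehyde without touching the alkynylsilane or the isopropenyl group.

**Step 6**
Reactants: 9 (3R)-3-(prop-1-en-2-yl)-7-(trimethylsilyl)hept-6-ynal
Product: 10 (3R)-3-(prop-1-en-2-yl)-7-(trimethylsilyl)hept-1-en-6-yn-1-yl trifluoromethanesulfonate (E/Z mixture)
Conditions: Tf2O, 2,6-di-tert-butyl-4-methylpyridine, CH2Cl2, 0 °C to rt
Reagents that add atoms: trifluoromethanesulfonic anhydride, O=S(=O)(OS(=O)(=O)C(F)(F)F)C(F)(F)F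
Why: O-Triflation of the enolisable aldehyde with Tf2O and a hindered pyridine base gives the enol triflate (both geometric isomers serve), and the stereocentre, β to the former carbonyl, is not at risk.

**Step 7**
Reactants: 10 enol triflate
Product: 12 methyl (4S)-4-(prop-1-en-2-yl)-8-(trimethylsilyl)octa-2,7-diynoate, via lithium acetylide 11 (not isolated)
Conditions: LiN(iPr)2 (2.2 equiv), THF, −78 °C; ClCO2Me, −78 °C
Reagents that add atoms: methyl chloroformate, COC(=O)Cl
Why: Amide-base elimination of the enol triflate (E2 or Fritsch–Buttenberg–Wiechell-type) should give the terminal alkyne as its acetylide, which the chloroformate acylates to the 2-ynoate (C10 and C1 from the aldehyde arm, C2 from the chloroformate).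

**Step 8**
Reactants: 12 methyl (4S)-4-(prop-1-en-2-yl)-8-(trimethylsilyl)octa-2,7-diynoate
Product: 13 methyl (2Z,4S)-3-methyl-4-(prop-1-en-2-yl)-8-(trimethylsilyl)oct-2-en-7-ynoate
Conditions: Me2CuLi (from MeLi, CuI), THF, −78 °C; MeOH at −78 °C
Reagents that add atoms: lithium dimethylcuprate, [Li+].C[Cu-]C
Why: syn-Carbocupration (conjugate addition) of the cuprate to the 2-ynoate at −78 °C and protonation with retention should place the new C20 methyl cis to H1, so that C9 and the ester are cis, which is the Z-configured C10=C1 bond the key step needs.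

**Step 9**
Reactants: 13 methyl (2Z,4S)-3-methyl-4-(prop-1-en-2-yl)-8-(trimethylsilyl)oct-2-en-7-ynoate
Product: 14 methyl (2Z,4R)-4-(3-hydroxyprop-1-en-2-yl)-3-methyl-8-(trimethylsilyl)oct-2-en-7-ynoate
Conditions: SeO2 (cat.), t-BuOOH, salicylic acid (cat.), CH2Cl2, rt
Reagents that add atoms: tert-butyl hydroperoxide, CC(C)(C)OO
Why: SeO2/t-BuOOH allylic oxidation (ene reaction, then [2,3]-shift) should hydroxylate the methyl of the electron-rich isopropenyl group in preference to the C9 methine and to the deactivated enoate.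

**Step 10**
Reactants: 14 methyl (2Z,4R)-4-(3-hydroxyprop-1-en-2-yl)-3-methyl-8-(trimethylsilyl)oct-2-en-7-ynoate, 15 triethyl orthoacetate
Product: 17 8-ethyl 1-methyl (2Z,4S)-3-methyl-5-methylidene-4-[4-(trimethylsilyl)but-3-yn-1-yl]oct-2-enedioate, via ketene acetal 16 (not isolated)
Conditions: EtCO2H (cat.), neat 15, 140 °C, EtOH distilled off
Reagents that add atoms: none
Why: Johnson–Claisen [3,3]-rearrangement of the mixed ketene acetal forms the C6–C7 bond at the alkene terminus and turns the former carbinol carbon into the exocyclic C8=C17 methylene.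

**Step 11**
Reactants: 17 diester
Product: 18 (2Z,4S)-3-methyl-5-methylidene-4-[4-(trimethylsilyl)but-3-yn-1-yl]oct-2-ene-1,8-diol
Conditions: iBu2AlH (5 equiv), CH2Cl2, −78 to 0 °C
Reagents that add atoms: none
Why: Hydride reduction with iBu2AlH takes both esters to primary alcohols, which step 12 tells apart because only one is allylic.

**Step 12**
Reactants: 18 diol
Product: 19 (2Z,4S)-8-hydroxy-3-methyl-5-methylidene-4-[4-(trimethylsilyl)but-3-yn-1-yl]oct-2-enal
Conditions: MnO2, CH2Cl2, rt
Reagents that add atoms: none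
Why: MnO2 oxidises only the allylic alcohol and should do so without Z-to-E isomerisation at room temperature.

**Step 13**
Reactants: 20 4-methoxybenzyl chloromethyl ether, 21 triphenylphosphine
Product: 22 {[(4-methoxybenzyl)oxy]methyl}triphenylphosphonium chloride
Conditions: toluene, rt to 50 °C
Reagents that add atoms: none
Why: SN2 quaternisation of the phosphine by the reactive α-chloro ether gives the Wittig salt.

**Step 14**
Reactants: 19 hydroxy enal, 22 phosphonium salt
Product: 23 (5S,6Z,8E)-9-[(4-methoxybenzyl)oxy]-6-methyl-4-methylidene-5-[4-(trimethylsilyl)but-3-yn-1-yl]nona-6,8-dien-1-ol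
Conditions: NaN(SiMe3)2 (3.2 equiv), THF, 0 °C (ylide); then 19, −78 to 0 °C
Reagents that add atoms: none
Why: Wittig alkoxymethylenation adds C3 with its oxygen as an enol ether and should give a separable E/Z mixture at C2=C3, of which the (E)-isomer 23 is carried on, while the C10=C1 geometry is kept at low temperature.

**Step 15**
Reactants: 23 dienol ether alcohol
Product: 24 (5S,6Z,8E)-9-[(4-methoxybenzyl)oxy]-6-methyl-4-methylidene-5-[4-(trimethylsilyl)but-3-yn-1-yl]nona-6,8-dienal
Conditions: SO3·pyridine, DMSO, iPr2NEt, CH2Cl2, 0 °C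
Reagents that add atoms: none
Why: Parikh–Doering oxidation gives the aldehyde under basic conditions that the acid-labile dienol ether tolerates.

**Step 16**
Reactants: 24 aldehyde, 25 methyl 2-[bis(2,2,2-trifluoroethoxy)phosphoryl]propanoate
Product: 26 methyl (2Z,7S,8Z,10E)-11-[(4-methoxybenzyl)oxy]-2,8-dimethyl-6-methylidene-7-[4-(trimethylsilyl)but-3-yn-1-yl]undeca-2,8,10-trienoate
Conditions: KN(SiMe3)2, 18-crown-6, THF, −78 °C
Reagents that add atoms: none
Why: The Still–Gennari variant of the Horner–Wadsworth–Emmons reaction should give the Z-trisubstituted enoate (ester cis to the chain), the dienophile geometry that sets C4.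

**Step 17**
Reactants: 26 triene
Product: 27 methyl 3β-[(4-methoxybenzyl)oxy]-14-(trimethylsilyl)-15,16-dinor-5β-labda-1,8(17)-dien-13-yn-18-oate
Conditions: toluene (0.01 M), BHT, iPr2NEt (cat.), 170 °C, sealed tube
Reagents that add atoms: none
Why: Concerted, asynchronous suprafacial [4+2] cycloaddition of the electron-rich C3=C2–C1=C10 alkoxydiene with the tethered C4=C5 Z-enoate; the closest known reaction type is the intramolecular Diels–Alder reaction of 1,7,9-decatrienoates with a (Z)-diene that carries an allylic stereocentre. Ring A closes as the cycloadduct cyclohexene (C5–C10 and C3–C4), and ring B closes as the fused six-membered ring through the C6–C9 chain. Because this chain leaves C10 from the inside (cis) position of the diene, it can reach C5 only in the exo orientation, which should give the cis ring fusion (H5 syn to the C10 methyl) with no trans-fused pathway. C4 is set by the dienophile geometry (methyl syn to H5, ester anti) and C3 by the E enol ether (alkoxy syn to C20; removed later as the ketone). The selectivity needed is the diene face: 1,3-allylic strain between the C9 substituents and C2–H holds H9 in the diene plane, so the C8 tether and C11 lie on opposite faces and the dienophile adds anti to C11, placing C11 cis to the C10 methyl as the target requires.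

**Step 18**
Reactants: 27 cycloadduct
Product: 28 3β-[(4-methoxybenzyl)oxy]-14-(trimethylsilyl)-15,16-dinor-5β-labda-1,8(17)-dien-13-yn-18-ol
Conditions: LiAlH4, THF, 0 °C to rt
Reagents that add atoms: none
Why: Hydride reduction with LiAlH4 takes the hindered neopentyl ester to the C18 alcohol, while the ethers, alkenes and the alkynylsilane are inert.

**Step 19**
Reactants: 28 alcohol
Product: 29 3β-[(4-methoxybenzyl)oxy]-15,16-dinor-5β-labda-1,8(17)-dien-13-yn-18-ol
Conditions: K2CO3, MeOH, rt
Reagents that add atoms: none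
Why: Base-catalysed methanolysis cleaves the C(sp)–Si bond selectively to the terminal alkyne.

**Step 20**
Reactants: 29 alkynol
Product: 31 allyl 18-[(allyloxycarbonyl)oxy]-3β-[(4-methoxybenzyl)oxy]-16-nor-5β-labda-1,8(17)-dien-13-yn-15-oate, via dilithium alkoxide acetylide 30 (not isolated)
Conditions: n-BuLi (2.2 equiv), THF, −78 °C; ClCO2CH2CH=CH2 (2.5 equiv), −78 to −20 °C
Reagents that add atoms: allyl chloroformate, C=CCOC(=O)Cl
Why: Double deprotonation (alcohol and terminal alkyne) and acylation with the chloroformate gives the allyl 2-ynoate (C15) and at the same time masks C18–OH as an allyl carbonate.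

**Step 21**
Reactants: 31 ynoate
Product: 32 allyl (13Z)-18-[(allyloxycarbonyl)oxy]-3β-[(4-methoxybenzyl)oxy]-5β-labda-1,8(17),13-trien-15-oate
Conditions: Me2CuLi (from MeLi, CuI), THF, −78 °C; MeOH at −78 °C
Reagents that add atoms: lithium dimethylcuprate, [Li+].C[Cu-]C
Why: syn-Carbocupration of the 2-ynoate and low-temperature protonation with retention should put the C16 methyl cis to H14, so that C12 and the ester are cis (13Z), faster than any attack on the allyl ester or carbonate.

**Step 22**
Reactants: 32 trienoate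
Product: 33 allyl (13Z)-18-[(allyloxycarbonyl)oxy]-3β-hydroxy-5β-labda-1,8(17),13-trien-15-oate
Conditions: DDQ, CH2Cl2/pH 7 buffer, 0 °C
Reagents that add atoms: none
Why: Oxidative cleavage of the 4-methoxybenzyl ether with DDQ (benzylic hydride abstraction, then hydrolysis) frees the allylic C3 alcohol under neutral conditions.

**Step 23**
Reactants: 33 allylic alcohol
Product: 34 allyl (13Z)-18-[(allyloxycarbonyl)oxy]-3-oxo-5β-labda-1,8(17),13-trien-15-oate
Conditions: Dess–Martin periodinane, NaHCO3, CH2Cl2, 0 °C to rt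
Reagents that add atoms: none
Why: Dess–Martin oxidation gives the enone and removes the C3 stereocentre; the carbonate cannot β-eliminate because C4 is quaternary.

**Step 24**
Reactants: 34 enone
Product: 35 allyl (13Z)-18-[(allyloxycarbonyl)oxy]-3-oxo-5β-labda-8(17),13-dien-15-oate
Conditions: [(Ph3P)CuH]6, benzene/H2O, rt
Reagents that add atoms: none
Why: Conjugate reduction with the copper hydride (Stryker reduction) should be selective for the enone over the isolated alkenes and the β,β-disubstituted enoate, and creates no stereocentre.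

**Step 25**
Reactants: 35 ketone
Product: 36 (13Z)-18-hydroxy-3-oxo-5β-labda-8(17),13-dien-15-oic acid
Conditions: Pd(PPh3)4 (cat.), morpholine, THF, 0 °C to rt
Reagents that add atoms: none
Why: Palladium-catalysed allyl transfer to morpholine (Tsuji–Trost-type deallylation) cleaves the allyl ester to the acid and the allyl carbonate, after loss of CO2, to the C18 alcohol under near-neutral conditions.

**Step 26**
Reactants: 36 hydroxy acid
Product: 38 (13Z)-18-acetoxy-3-oxo-5β-labda-8(17),13-dien-15-oic acid, via mixed anhydride 37 (not isolated)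
Conditions: Ac2O, pyridine, DMAP (cat.), CH2Cl2, 0 °C to rt; then H2O/THF
Reagents that add atoms: acetic anhydride, CC(=O)OC(C)=O
Why: Pyridine/DMAP-catalysed acetylation esterifies the primary C18 alcohol, and the mixed anhydride formed at C15 is hydrolysed in the aqueous step.

**Compound list**
1 | (R)-(+)-limonene | CC1=CC[C@@H](CC1)C(C)=C | starting material
2 | (4R)-limonene 1,2-oxide (cis/trans mixture) | CC12OC1C[C@@H](CC2)C(C)=C | intermediate
3 | (4R)-p-menth-8-ene-1,2-diol (limonene-1,2-diol) | CC1(O)C(O)C[C@@H](CC1)C(C)=C | intermediate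
4 | (3R)-6-oxo-3-(prop-1-en-2-yl)heptanal | O=CC[C@@H](CCC(C)=O)C(C)=C | intermediate
5 | (5R)-7,7-dimethoxy-5-(prop-1-en-2-yl)heptan-2-one | COC(OC)C[C@@H](CCC(C)=O)C(C)=C | intermediate
6 | diethyl (5R)-7,7-dimethoxy-5-(prop-1-en-2-yl)hept-1-en-2-yl phosphate | COC(OC)C[C@@H](CCC(=C)OP(=O)(OCC)OCC)C(C)=C | intermediate
7 | [(5R)-7,7-dimethoxy-5-(prop-1-en-2-yl)hept-1-yn-1-yl]lithium | COC(OC)C[C@@H](CCC#C[Li])C(C)=C | intermediate
8 | [(5R)-7,7-dimethoxy-5-(prop-1-en-2-yl)hept-1-yn-1-yl]trimethylsilane | COC(OC)C[C@@H](CCC#C[Si](C)(C)C)C(C)=C | intermediate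
9 | (3R)-3-(prop-1-en-2-yl)-7-(trimethylsilyl)hept-6-ynal | O=CC[C@@H](CCC#C[Si](C)(C)C)C(C)=C | intermediate
10 | (3R)-3-(prop-1-en-2-yl)-7-(trimethylsilyl)hept-1-en-6-yn-1-yl trifluoromethanesulfonate (E/Z mixture) | FC(F)(F)S(=O)(=O)OC=C[C@@H](CCC#C[Si](C)(C)C)C(C)=C | intermediate
11 | [(3S)-3-(prop-1-en-2-yl)-7-(trimethylsilyl)hepta-1,6-diyn-1-yl]lithium | [Li]C#C[C@@H](CCC#C[Si](C)(C)C)C(C)=C | intermediate
12 | methyl (4S)-4-(prop-1-en-2-yl)-8-(trimethylsilyl)octa-2,7-diynoate | COC(=O)C#C[C@@H](CCC#C[Si](C)(C)C)C(C)=C | intermediate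
13 | methyl (2Z,4S)-3-methyl-4-(prop-1-en-2-yl)-8-(trimethylsilyl)oct-2-en-7-ynoate | COC(=O)\C=C(C)/[C@@H](CCC#C[Si](C)(C)C)C(C)=C | intermediate
14 | methyl (2Z,4R)-4-(3-hydroxyprop-1-en-2-yl)-3-methyl-8-(trimethylsilyl)oct-2-en-7-ynoate | COC(=O)\C=C(C)/[C@@H](CCC#C[Si](C)(C)C)C(=C)CO | intermediate
15 | triethyl orthoacetate | CCOC(C)(OCC)OCC | starting material
16 | methyl (2Z,4R)-4-{3-[(1-ethoxyethenyl)oxy]prop-1-en-2-yl}-3-methyl-8-(trimethylsilyl)oct-2-en-7-ynoate (ketene acetal) | COC(=O)\C=C(C)/[C@@H](CCC#C[Si](C)(C)C)C(=C)COC(=C)OCC | intermediate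
17 | 8-ethyl 1-methyl (2Z,4S)-3-methyl-5-methylidene-4-[4-(trimethylsilyl)but-3-yn-1-yl]oct-2-enedioate | CCOC(=O)CCC(=C)[C@H](CCC#C[Si](C)(C)C)/C(C)=C\C(=O)OC | intermediate
18 | (2Z,4S)-3-methyl-5-methylidene-4-[4-(trimethylsilyl)but-3-yn-1-yl]oct-2-ene-1,8-diol | OCCCC(=C)[C@H](CCC#C[Si](C)(C)C)/C(C)=C\CO | intermediate
19 | (2Z,4S)-8-hydroxy-3-methyl-5-methylidene-4-[4-(trimethylsilyl)but-3-yn-1-yl]oct-2-enal | OCCCC(=C)[C@H](CCC#C[Si](C)(C)C)/C(C)=C\C=O | intermediate
20 | 4-methoxybenzyl chloromethyl ether | COc1ccc(COCCl)cc1 | starting material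
21 | triphenylphosphine | c1ccc(cc1)P(c1ccccc1)c1ccccc1 | starting material
22 | {[(4-methoxybenzyl)oxy]methyl}triphenylphosphonium chloride | COc1ccc(COC[P+](c2ccccc2)(c2ccccc2)c2ccccc2)cc1.[Cl-] | intermediate
23 | (5S,6Z,8E)-9-[(4-methoxybenzyl)oxy]-6-methyl-4-methylidene-5-[4-(trimethylsilyl)but-3-yn-1-yl]nona-6,8-dien-1-ol | OCCCC(=C)[C@H](CCC#C[Si](C)(C)C)/C(C)=C\C=C\OCc1ccc(OC)cc1 | intermediate
24 | (5S,6Z,8E)-9-[(4-methoxybenzyl)oxy]-6-methyl-4-methylidene-5-[4-(trimethylsilyl)but-3-yn-1-yl]nona-6,8-dienal | O=CCCC(=C)[C@H](CCC#C[Si](C)(C)C)/C(C)=C\C=C\OCc1ccc(OC)cc1 | intermediate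
25 | methyl 2-[bis(2,2,2-trifluoroethoxy)phosphoryl]propanoate | COC(=O)C(C)P(=O)(OCC(F)(F)F)OCC(F)(F)F | starting material
26 | methyl (2Z,7S,8Z,10E)-11-[(4-methoxybenzyl)oxy]-2,8-dimethyl-6-methylidene-7-[4-(trimethylsilyl)but-3-yn-1-yl]undeca-2,8,10-trienoate | COC(=O)/C(C)=C\CCC(=C)[C@H](CCC#C[Si](C)(C)C)/C(C)=C\C=C\OCc1ccc(OC)cc1 | intermediate
27 | methyl 3β-[(4-methoxybenzyl)oxy]-14-(trimethylsilyl)-15,16-dinor-5β-labda-1,8(17)-dien-13-yn-18-oate | C=C1CC[C@H]2[C@](C)(C=C[C@H](OCc3ccc(OC)cc3)[C@@]2(C)C(=O)OC)[C@H]1CCC#C[Si](C)(C)C | intermediate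
28 | 3β-[(4-methoxybenzyl)oxy]-14-(trimethylsilyl)-15,16-dinor-5β-labda-1,8(17)-dien-13-yn-18-ol | C=C1CC[C@H]2[C@](C)(C=C[C@H](OCc3ccc(OC)cc3)[C@@]2(C)CO)[C@H]1CCC#C[Si](C)(C)C | intermediate
29 | 3β-[(4-methoxybenzyl)oxy]-15,16-dinor-5β-labda-1,8(17)-dien-13-yn-18-ol | C=C1CC[C@H]2[C@](C)(C=C[C@H](OCc3ccc(OC)cc3)[C@@]2(C)CO)[C@H]1CCC#C | intermediate
30 | dilithium alkoxide acetylide of 29 | C=C1CC[C@H]2[C@](C)(C=C[C@H](OCc3ccc(OC)cc3)[C@@]2(C)CO[Li])[C@H]1CCC#C[Li] | intermediate
31 | allyl 18-[(allyloxycarbonyl)oxy]-3β-[(4-methoxybenzyl)oxy]-16-nor-5β-labda-1,8(17)-dien-13-yn-15-oate | C=C1CC[C@H]2[C@](C)(C=C[C@H](OCc3ccc(OC)cc3)[C@@]2(C)COC(=O)OCC=C)[C@H]1CCC#CC(=O)OCC=C | intermediate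
32 | allyl (13Z)-18-[(allyloxycarbonyl)oxy]-3β-[(4-methoxybenzyl)oxy]-5β-labda-1,8(17),13-trien-15-oate | C=C1CC[C@H]2[C@](C)(C=C[C@H](OCc3ccc(OC)cc3)[C@@]2(C)COC(=O)OCC=C)[C@H]1CC/C(C)=C\C(=O)OCC=C | intermediate
33 | allyl (13Z)-18-[(allyloxycarbonyl)oxy]-3β-hydroxy-5β-labda-1,8(17),13-trien-15-oate | C=C1CC[C@H]2[C@](C)(C=C[C@H](O)[C@@]2(C)COC(=O)OCC=C)[C@H]1CC/C(C)=C\C(=O)OCC=C | intermediate
34 | allyl (13Z)-18-[(allyloxycarbonyl)oxy]-3-oxo-5β-labda-1,8(17),13-trien-15-oate | C=C1CC[C@H]2[C@](C)(C=CC(=O)[C@@]2(C)COC(=O)OCC=C)[C@H]1CC/C(C)=C\C(=O)OCC=C | intermediate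
35 | allyl (13Z)-18-[(allyloxycarbonyl)oxy]-3-oxo-5β-labda-8(17),13-dien-15-oate | C=C1CC[C@H]2[C@](C)(CCC(=O)[C@@]2(C)COC(=O)OCC=C)[C@H]1CC/C(C)=C\C(=O)OCC=C | intermediate
36 | (13Z)-18-hydroxy-3-oxo-5β-labda-8(17),13-dien-15-oic acid | C=C1CC[C@H]2[C@](C)(CCC(=O)[C@@]2(C)CO)[C@H]1CC/C(C)=C\C(=O)O | intermediate
37 | acetic (13Z)-18-acetoxy-3-oxo-5β-labda-8(17),13-dien-15-oic anhydride | C=C1CC[C@H]2[C@](C)(CCC(=O)[C@@]2(C)COC(C)=O)[C@H]1CC/C(C)=C\C(=O)OC(C)=O | intermediate
38 | (13Z)-18-acetoxy-3-oxo-5β-labda-8(17),13-dien-15-oic acid, (4R,5S,9S,10R) | C=C1CC[C@H]2[C@](C)(CCC(=O)[C@@]2(C)COC(C)=O)[C@H]1CC/C(C)=C\C(=O)O | target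

**Step count**
Total: 26 steps. Longest linear sequence: 25 steps (1–12 and 14–26 from limonene); step 13 is a one-step branch that makes the Wittig salt.

**Steps most likely to fail**

Step 17. The cycloaddition joins a fully substituted diene terminus to a trisubstituted enoate and may need a temperature at which a suprafacial 1,5-hydrogen shift of H9 into the diene competes. That shift would erase the C9 centre and the Z-diene geometry; thermal loss of the enol ether is a second drain. The fallback raises the dienophile reactivity by changing the activating group to an aldehyde. Setting out from 26, iBu2AlH at −78 °C should give the allylic alcohol F1, and MnO2 the Z-enal F2. The enal should cyclise through the same transition-state geometry at 60–80 °C to the cycloadduct aldehyde F3, which NaBH4 reduces to the alcohol, so the route is rejoined at 28.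

Step 14. The ylide may give poor E/Z control at the new C2=C3 enol ether bond, and as a base it may isomerise the Z-enal or deprotonate at C9. The fallback is a Horner–Wittig sequence starting from 19. The phosphine oxide F4 (made by O-alkylation of (hydroxymethyl)diphenylphosphine oxide with 4-methoxybenzyl chloride) is lithiated with LiN(iPr)2 at −78 °C and added to 19. The diastereomeric adducts are separated, and the threo β-hydroxy phosphine oxide F5 undergoes stereospecific syn-elimination with KH to the (E)-enol ether only, which returns to the route at 23.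

Step 9. The allylic oxidation may run on to the enal or attack the C9 methine or the enoate methyl, costing material and the integrity of C9. The fallback goes from 13 through an epoxide. mCPBA should epoxidise only the electron-rich isopropenyl alkene to give the epoxide F6. The trivalent titanium reagent Cp2TiCl (from Cp2TiCl2 and Mn) then opens the epoxide to the tertiary radical, and loss of a methyl hydrogen gives the 2-substituted allylic alcohol, returning to the route at 14.

**Further compounds**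
F1 | step 17 | (2Z,7S,8Z,10E)-11-[(4-methoxybenzyl)oxy]-2,8-dimethyl-6-methylidene-7-[4-(trimethylsilyl)but-3-yn-1-yl]undeca-2,8,10-trien-1-ol | OC/C(C)=C\CCC(=C)[C@H](CCC#C[Si](C)(C)C)/C(C)=C\C=C\OCc1ccc(OC)cc1
F2 | step 17 | (2Z,7S,8Z,10E)-11-[(4-methoxybenzyl)oxy]-2,8-dimethyl-6-methylidene-7-[4-(trimethylsilyl)but-3-yn-1-yl]undeca-2,8,10-trienal | O=C/C(C)=C\CCC(=C)[C@H](CCC#C[Si](C)(C)C)/C(C)=C\C=C\OCc1ccc(OC)cc1
F3 | step 17 | 3β-[(4-methoxybenzyl)oxy]-14-(trimethylsilyl)-15,16-dinor-5β-labda-1,8(17)-dien-13-yn-18-al | C=C1CC[C@H]2[C@](C)(C=C[C@H](OCc3ccc(OC)cc3)[C@@]2(C)C=O)[C@H]1CCC#C[Si](C)(C)C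
F4 | step 14 | {[(4-methoxybenzyl)oxy]methyl}diphenylphosphine oxide | COc1ccc(COCP(=O)(c2ccccc2)c2ccccc2)cc1
F5 | step 14 | threo β-hydroxy phosphine oxide adduct of 19 and F4 | OCCCC(=C)[C@H](CCC#C[Si](C)(C)C)/C(C)=C\C(O)C(OCc1ccc(OC)cc1)P(=O)(c1ccccc1)c1ccccc1
F6 | step 9 | methyl (2Z,4R)-3-methyl-4-(2-methyloxiran-2-yl)-8-(trimethylsilyl)oct-2-en-7-ynoate | COC(=O)\C=C(C)/[C@@H](CCC#C[Si](C)(C)C)C1(C)CO1
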